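At the reading, 15 min after mixing, you want the average chain length in two flasks that differ in their impurity.

    2 initiator → spent initiator B (k1 = 7400 M⁻¹ s⁻¹)
    living end → dead end C (k2 = 0.043 s⁻¹)
    free monomer + initiator → living end + monomer in chains (k3 = 120 M⁻¹ s⁻¹)
    free monomer + living end → monomer in chains + living end, rate k4*[living end]*[free monomer] (k4 = 190 M⁻¹ s⁻¹)
    initiator + impurity → spent initiator A (k5 = 2.5 × 10⁶ M⁻¹ s⁻¹)

- larch: free monomer 15 mM; initiator 75 µM; impurity 8.0 µM; time 15 min
- cedar: free monomer 15 mM; initiator 75 µM; impurity 30 µM; time 15 min

- which of the two ends with the longer chains by the average number of monomer units in a chain (chains begun, living or dead) ("neither" if they lie within 10%) (larch / cedar / neither)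
- average number of monomer units in a chain (chains begun, living or dead) at the end, larch
- average number of monomer units in a chain (chains begun, living or dead) at the end, cedar

- a step written with two of one species runs at k times the square of its concentration and takes two of it each time
- the average divides the monomer in chains by the number of chains begun, living and dead together
- run time (larch): 15 min

The quantity to carry is the kinetic chain length ν, the number of units one living end adds in its life at the charged monomer concentration:

ν = 190 M⁻¹ s⁻¹ × [free monomer] / 0.043 s⁻¹ = 66.3

At one end of the possible flasks, few chains begin, [free monomer] hardly drops, and each chain reaches ν in either recipe. At the other end, every initiator that escapes impurity begins a chain. Impurity strikes first in both flasks, since it takes initiator at 187 s⁻¹ against 1.80 s⁻¹ for initiation, so at most 67.0 µM of chains begin in larch and 45.0 µM in cedar. Joining the two ends, with first-order death of the living ends and the first unit of each chain set aside: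

x = 190 M⁻¹ s⁻¹ × [chains begun] / 0.043 s⁻¹

average = ν(1 − e^(−x)) / x

The second end therefore gives 57.4 for larch and 60.1 for cedar. In larch, initiator at first destroys itself at 0.992 s⁻¹, less than its initiation rate but of the same order, so it splits and I place each flask midway:

larch 61.8, cedar 63.2, verdict neither

The forecast says neither, with 60 for larch and 62 for cedar, below my larch figure: “Living ends die at 0.043 /s, so they are gone well before 15 min.”

The simulation gives neither, with 59.8 in larch and 61.8 in cedar; larch stands at 90.2% of ν. At 0.255 min in larch, living end has a half-life of 0.27 min, shorter than the 2.2 min of free monomer by growth, and free monomer ends at 78.7% of its charge. The average in larch moves by 6 units at 13.4 mM or 16.6 mM of free monomer, or at 18.2 µM or 171 µM of initiator. A neighbour of larch with 38 mM of free monomer has ν = 168, and its 0.0606 mM of dead end C turns that into 147; computed, 148.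

The constants used here are made up.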